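## Plan

- Numbering: chromene O1, C2, C3, C4, C4a, C5 to C8, C8a; side chain C1' to C13'.
- Cuts: the C3=C4 double bond goes back to a C4 ketone. Then C2–C3 is cut (carbene C–H insertion), then C3–C4 (acylation of a diazomethane), O1–C2 (Mitsunobu), C4–C4a (ortho-formylation) and last the alkene of phytol.
- Enabling feature: the tetrasubstituted C2 on O1 is the carbon of a secondary aryl alkyl ether plus one bond to C3. Its C–H bond is alpha to O1 and six atoms from a carbene at C3, so the pyran ring (O1, C2, C3, C4, C4a, C8a) can be closed onto that C–H bond.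
- Forward: phytol gives the C18 methyl carbinol and 2,5-dimethylhydroquinone gives the silylated salicylaldehyde. They are joined at O1–C2, C4 is oxidised, C3 is added as a diazomethyl group, the pyranone ring closes, and the ketone becomes the alkene before desilylation.
- Stereochemistry: C4' and C8' come from natural phytol. C2 is set as R by a ketoreductase, inverted to S in the Mitsunobu step and kept by the retentive insertion.

Key step: step 9

Remark: the target is read as the (2S,4'R,8'R) isomer written in the SMILES; paraformaldehyde is written as its monomer, and C4 of alcohol 15 is carried as an epimer mixture because it becomes sp2 one step later.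

## Route

Step 1
Reactants: 1 natural phytol, (2E,7R,11R)-3,7,11,15-tetramethylhexadec-2-en-1-ol
Product: 3 (6R,10R)-6,10,14-trimethylpentadecan-2-one, via secondary ozonide 2 (not isolated)
Conditions: O3, CH2Cl2, −78 °C; then PPh3, −78 °C to rt
Reagents that add atoms: ozone, [O-][O+]=O
Why: Ozonolysis (Criegee mechanism) cleaves the only C=C bond of 1, and reduction of the ozonide with PPh3 should release the methyl ketone without touching the two remote methyl-bearing stereocentres.

Step 2
Reactants: 3 (6R,10R)-6,10,14-trimethylpentadecan-2-one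
Product: 4 (2R,6R,10R)-6,10,14-trimethylpentadecan-2-ol
Conditions: (R)-selective alcohol dehydrogenase from Lactobacillus kefir, NADP+ (cat.), i-PrOH/phosphate buffer pH 7 (MgCl2 1 mM), 30 °C
Reagents that add atoms: none
Why: Enzymatic asymmetric ketone reduction with an anti-Prelog alcohol dehydrogenase, which tells the methyl group from the long chain and delivers hydride to the si face, should set the carbinol centre as R while isopropanol regenerates the cofactor.

Step 3
Reactants: 5 2,5-dimethylbenzene-1,4-diol (2,5-dimethylhydroquinone), in threefold excess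
Product: 6 4-(tert-butyldimethylsilyloxy)-2,5-dimethylphenol
Conditions: TBSCl (limiting), imidazole, DMF, 0 °C to rt
Reagents that add atoms: tert-butyldimethylsilyl chloride, CC(C)(C)[Si](C)(C)Cl
Why: Silylation of a phenol with TBSCl and imidazole should stop at the mono-ether when the symmetrical diol is in excess, and unreacted 5 can be recovered.

Step 4
Reactants: 6 4-(tert-butyldimethylsilyloxy)-2,5-dimethylphenol; 7 paraformaldehyde
Product: 8 5-(tert-butyldimethylsilyloxy)-2-hydroxy-3,6-dimethylbenzaldehyde
Conditions: MgCl2, Et3N, MeCN, reflux; cold dilute aq. HCl work-up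
Reagents that add atoms: none
Why: In this magnesium-mediated ortho-formylation (Casnati–Skattebøl reaction) the magnesium phenoxide should direct formaldehyde to the only free ortho position, and a second formaldehyde oxidises the benzylic alkoxide to the aldehyde.

Step 5
Reactants: 4 (2R,6R,10R)-6,10,14-trimethylpentadecan-2-ol; 8 5-(tert-butyldimethylsilyloxy)-2-hydroxy-3,6-dimethylbenzaldehyde
Product: 9 5-(tert-butyldimethylsilyloxy)-3,6-dimethyl-2-[(2S,6R,10R)-6,10,14-trimethylpentadecan-2-yloxy]benzaldehyde
Conditions: PPh3, DIAD, THF, 0 °C to rt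
Reagents that add atoms: none
Why: In this Mitsunobu etherification the acidic, chelated salicylaldehyde-type phenol should displace the alkoxyphosphonium group of 4 in an SN2 step, so the R carbinol centre becomes the S ether centre by inversion.

Step 6
Reactants: 9 5-(tert-butyldimethylsilyloxy)-3,6-dimethyl-2-[(2S,6R,10R)-6,10,14-trimethylpentadecan-2-yloxy]benzaldehyde
Product: 10 5-(tert-butyldimethylsilyloxy)-3,6-dimethyl-2-[(2S,6R,10R)-6,10,14-trimethylpentadecan-2-yloxy]benzoic acid
Conditions: NaClO2, NaH2PO4, 2-methyl-2-butene, t-BuOH/THF/H2O, 0 °C to rt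
Reagents that add atoms: sodium chlorite, [Na+].[O-]Cl=O
Why: Pinnick oxidation should convert the hindered, non-enolisable aryl aldehyde into the acid under buffered conditions that spare both ethers, with 2-methyl-2-butene trapping hypochlorous acid before it chlorinates the electron-rich ring.

Step 7
Reactants: 10 5-(tert-butyldimethylsilyloxy)-3,6-dimethyl-2-[(2S,6R,10R)-6,10,14-trimethylpentadecan-2-yloxy]benzoic acid
Product: 11 5-(tert-butyldimethylsilyloxy)-3,6-dimethyl-2-[(2S,6R,10R)-6,10,14-trimethylpentadecan-2-yloxy]benzoyl chloride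
Conditions: (COCl)2, DMF (cat.), CH2Cl2, 0 °C to rt; evaporate, use crude
Reagents that add atoms: oxalyl chloride, ClC(=O)C(=O)Cl
Why: Acid chloride formation through the Vilsmeier-type chloroiminium ion should proceed under conditions that leave the ether stereocentre and the aryl silyl ether intact.

Step 8
Reactants: 11 5-(tert-butyldimethylsilyloxy)-3,6-dimethyl-2-[(2S,6R,10R)-6,10,14-trimethylpentadecan-2-yloxy]benzoyl chloride; 12 trimethylsilyldiazomethane
Product: 13 2-diazo-1-{5-(tert-butyldimethylsilyloxy)-3,6-dimethyl-2-[(2S,6R,10R)-6,10,14-trimethylpentadecan-2-yloxy]phenyl}ethanone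
Conditions: Et3N, THF/MeCN, 0 °C to rt; aq. NaHCO3 work-up
Reagents that add atoms: none
Why: In this acylation of a diazoalkane (Arndt–Eistert-type diazoketone synthesis) the diazo carbon of 12 should attack the aroyl chloride, and the C-silyl group is lost to chloride or on aqueous work-up to leave the diazomethyl ketone.

Step 9
Reactants: 13 2-diazo-1-{5-(tert-butyldimethylsilyloxy)-3,6-dimethyl-2-[(2S,6R,10R)-6,10,14-trimethylpentadecan-2-yloxy]phenyl}ethanone
Product: 14 (2S)-6-(tert-butyldimethylsilyloxy)-2,5,8-trimethyl-2-[(4R,8R)-4,8,12-trimethyltridecyl]chroman-4-one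
Conditions: Rh2(OAc)4 (1 mol %), CH2Cl2, 40 °C, slow addition of 13 at high dilution
Reagents that add atoms: none
Why: Rh2(OAc)4, a divalent rhodium carboxylate, should bind the diazo carbon of 13 and expel dinitrogen, and the electrophilic carbenoid at the future C3 then inserts into the C2–H bond through a concerted three-centre transition state in which a lone pair of O1 stabilises the positive charge building at C2. The closest known reaction type is the dirhodium-catalysed intramolecular C–H insertion of 2-alkoxyaryl α-diazoketones to chroman-4-ones, applied here to the methine of a secondary alkyl ether, the electronically most activated kind of C–H bond for it. The pyranone ring (O1, C2, C3, C4, C4a, C8a) closes by forming C2–C3 as a 1,6-insertion to a six-membered ring, since the atom that would give a five-membered ring is O1 and carries no hydrogen. C2 becomes tetrasubstituted with retention because the carbenoid carbon takes the place of the departing hydrogen on the same face, so its S configuration is dictated by the S ether centre of 13. The step needs site selectivity for C2–H over the O1 lone pair (oxonium ylide, then Stevens shift to a benzofuran-3-one), over the methyl and C1' hydrogens of the ether (seven-membered closures) and over the primary benzylic hydrogens of the C5 methyl group (a strained five-membered closure to an indanone). It rests on the tertiary α-oxy character of C2–H, on the low nucleophilicity and crowding of the doubly ortho-flanked aryl ether oxygen, whose ylide has no stabilised migrating group and can revert to the carbenoid, and on slow addition, which suppresses carbene dimerisation.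

Step 10
Reactants: 14 (2S)-6-(tert-butyldimethylsilyloxy)-2,5,8-trimethyl-2-[(4R,8R)-4,8,12-trimethyltridecyl]chroman-4-one
Product: 15 (2S,4RS)-6-(tert-butyldimethylsilyloxy)-2,5,8-trimethyl-2-[(4R,8R)-4,8,12-trimethyltridecyl]chroman-4-ol
Conditions: NaBH4, CeCl3·7H2O, MeOH/THF, −20 to 0 °C
Reagents that add atoms: none
Why: Borohydride reduction of the aryl ketone promoted by CeCl3 is fast and only weakly basic, so the carbonyl should be removed before retro-oxa-Michael ring opening can scramble C2, and the new C4 carbinol centre forms as an epimer mixture that is erased in the next step.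

Step 11
Reactants: 15 (2S,4RS)-6-(tert-butyldimethylsilyloxy)-2,5,8-trimethyl-2-[(4R,8R)-4,8,12-trimethyltridecyl]chroman-4-ol
Product: 17 (2S)-6-(tert-butyldimethylsilyloxy)-2,5,8-trimethyl-2-[(4R,8R)-4,8,12-trimethyltridecyl]-2H-chromene, via sulfamate ester salt 16 (not isolated)
Conditions: Burgess reagent (MeO2CN−SO2N+Et3), THF, rt then 50 °C
Reagents that add atoms: none
Why: In this Burgess dehydration the benzylic alcohol becomes a sulfamate ester that should undergo thermal syn elimination with a C3 hydrogen (each C4 epimer has one), giving the C3=C4 bond under neutral conditions that do not ionise the allylic C2–O1 bond.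

Step 12
Reactants: 17 (2S)-6-(tert-butyldimethylsilyloxy)-2,5,8-trimethyl-2-[(4R,8R)-4,8,12-trimethyltridecyl]-2H-chromene
Product: 18 (2S)-2,5,8-trimethyl-2-[(4R,8R)-4,8,12-trimethyltridecyl]-2H-chromen-6-ol
Conditions: Bu4NF, AcOH, THF, 0 °C, under argon
Reagents that add atoms: none
Why: Fluoride-induced cleavage of the aryl silyl ether, buffered with acetic acid so that the air-sensitive phenoxide is protonated at once, should free the phenol without exposing the chromene or C2 to base.

## Compound list

1 | natural phytol, (2E,7R,11R)-3,7,11,15-tetramethylhexadec-2-en-1-ol | OC/C=C(\C)CCC[C@H](C)CCC[C@H](C)CCCC(C)C | starting material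
2 | secondary ozonide of 1, 3-(hydroxymethyl)-5-methyl-5-[(4R,8R)-4,8,12-trimethyltridecyl]-1,2,4-trioxolane (ring diastereomers) | OCC1OOC(C)(CCC[C@H](C)CCC[C@H](C)CCCC(C)C)O1 | intermediate (not isolated)
3 | (6R,10R)-6,10,14-trimethylpentadecan-2-one | CC(=O)CCC[C@H](C)CCC[C@H](C)CCCC(C)C | intermediate
4 | (2R,6R,10R)-6,10,14-trimethylpentadecan-2-ol | O[C@H](C)CCC[C@H](C)CCC[C@H](C)CCCC(C)C | intermediate
5 | 2,5-dimethylbenzene-1,4-diol (2,5-dimethylhydroquinone) | Cc1cc(O)c(C)cc1O | starting material
6 | 4-(tert-butyldimethylsilyloxy)-2,5-dimethylphenol | Cc1cc(O[Si](C)(C)C(C)(C)C)c(C)cc1O | intermediate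
7 | paraformaldehyde (as formaldehyde) | C=O | starting material
8 | 5-(tert-butyldimethylsilyloxy)-2-hydroxy-3,6-dimethylbenzaldehyde | Cc1cc(O[Si](C)(C)C(C)(C)C)c(C)c(C=O)c1O | intermediate
9 | 5-(tert-butyldimethylsilyloxy)-3,6-dimethyl-2-[(2S,6R,10R)-6,10,14-trimethylpentadecan-2-yloxy]benzaldehyde | Cc1cc(O[Si](C)(C)C(C)(C)C)c(C)c(C=O)c1O[C@@H](C)CCC[C@H](C)CCC[C@H](C)CCCC(C)C | intermediate
10 | 5-(tert-butyldimethylsilyloxy)-3,6-dimethyl-2-[(2S,6R,10R)-6,10,14-trimethylpentadecan-2-yloxy]benzoic acid | Cc1cc(O[Si](C)(C)C(C)(C)C)c(C)c(C(=O)O)c1O[C@@H](C)CCC[C@H](C)CCC[C@H](C)CCCC(C)C | intermediate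
11 | 5-(tert-butyldimethylsilyloxy)-3,6-dimethyl-2-[(2S,6R,10R)-6,10,14-trimethylpentadecan-2-yloxy]benzoyl chloride | Cc1cc(O[Si](C)(C)C(C)(C)C)c(C)c(C(=O)Cl)c1O[C@@H](C)CCC[C@H](C)CCC[C@H](C)CCCC(C)C | intermediate
12 | trimethylsilyldiazomethane | C[Si](C)(C)C=[N+]=[N-] | starting material
13 | 2-diazo-1-{5-(tert-butyldimethylsilyloxy)-3,6-dimethyl-2-[(2S,6R,10R)-6,10,14-trimethylpentadecan-2-yloxy]phenyl}ethanone | Cc1cc(O[Si](C)(C)C(C)(C)C)c(C)c(C(=O)C=[N+]=[N-])c1O[C@@H](C)CCC[C@H](C)CCC[C@H](C)CCCC(C)C | intermediate
14 | (2S)-6-(tert-butyldimethylsilyloxy)-2,5,8-trimethyl-2-[(4R,8R)-4,8,12-trimethyltridecyl]chroman-4-one | Cc1cc(O[Si](C)(C)C(C)(C)C)c(C)c2c1O[C@@](C)(CCC[C@H](C)CCC[C@H](C)CCCC(C)C)CC2=O | intermediate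
15 | (2S,4RS)-6-(tert-butyldimethylsilyloxy)-2,5,8-trimethyl-2-[(4R,8R)-4,8,12-trimethyltridecyl]chroman-4-ol | Cc1cc(O[Si](C)(C)C(C)(C)C)c(C)c2c1O[C@@](C)(CCC[C@H](C)CCC[C@H](C)CCCC(C)C)CC2O | intermediate
16 | triethylammonium salt of the C4 O-[N-(methoxycarbonyl)sulfamate] of 15 | Cc1cc(O[Si](C)(C)C(C)(C)C)c(C)c2c1O[C@@](C)(CCC[C@H](C)CCC[C@H](C)CCCC(C)C)CC2OS(=O)(=O)[N-]C(=O)OC.CC[NH+](CC)CC | intermediate (not isolated)
17 | (2S)-6-(tert-butyldimethylsilyloxy)-2,5,8-trimethyl-2-[(4R,8R)-4,8,12-trimethyltridecyl]-2H-chromene | Cc1cc(O[Si](C)(C)C(C)(C)C)c(C)c2c1O[C@@](C)(CCC[C@H](C)CCC[C@H](C)CCCC(C)C)C=C2 | intermediate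
18 | (2S)-2,5,8-trimethyl-2-[(4R,8R)-4,8,12-trimethyltridecyl]-2H-chromen-6-ol | Cc1cc(O)c(C)c2c1O[C@@](C)(CCC[C@H](C)CCC[C@H](C)CCCC(C)C)C=C2 | target

## Count and risks

Total step count: 12. Longest linear sequence: 10 steps (steps 1, 2 and 5 to 12; the arene branch, steps 3, 4 and 5 to 12, is equally long).

Steps most likely to fail:

1. Step 9. The carbenoid may be captured by the O1 lone pair and rearrange, or dimerise, instead of inserting into the C2–H bond, which would cost material though not configuration. The fallback sets out from 5 (with ketone 3) and comes back at 14. Friedel–Crafts acetylation of 5 (AcOH, BF3·OEt2, 90 °C) would give 1-(2,5-dihydroxy-3,6-dimethylphenyl)ethanone F1. Kabbe condensation of F1 with 3 (pyrrolidine, toluene, reflux with removal of water) would give (2RS)-6-hydroxy-2,5,8-trimethyl-2-[(4R,8R)-4,8,12-trimethyltridecyl]chroman-4-one F2. Silylation (TBSCl, imidazole, DMF) would give the C2-epimeric silyl chromanone F3. Preparative HPLC on a chiral stationary phase would then separate 14 from the (2R) epimer of 14 F4, which is set aside. This gives up stereocontrol at C2 in exchange for a ring closure that does not depend on a carbene.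

2. Step 5. The redox condensation may be slow at the doubly ortho-flanked phenol, so that the activated alcohol eliminates or inversion is incomplete. The fallback sets out from 4 and comes back at 9. Mesylation (MsCl, Et3N, CH2Cl2, 0 °C) would give (2R,6R,10R)-6,10,14-trimethylpentadecan-2-yl methanesulfonate F5. SN2 displacement of F5 by the cesium phenoxide of 8 (Cs2CO3, DMF, 50 °C) should then give 9 with the same inversion.

3. Step 2. The enzyme may accept the very lipophilic C18 ketone poorly in aqueous medium, or its R selectivity may erode. The fallback sets out from 3 and comes back at 4. Reduction with NaBH4 (MeOH, 0 °C) would give (2RS,6R,10R)-6,10,14-trimethylpentadecan-2-ol F6. Dynamic kinetic resolution of F6 (immobilised Candida antarctica lipase B, isopropenyl acetate, (C5Ph5)Ru(CO)2Cl, KOt-Bu, Na2CO3, toluene, rt) would give (2R,6R,10R)-6,10,14-trimethylpentadecan-2-yl acetate F7. Methanolysis of F7 (K2CO3, MeOH) would give 4.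

## Further compounds

F1 | step 9 | 1-(2,5-dihydroxy-3,6-dimethylphenyl)ethanone | CC(=O)c1c(O)c(C)cc(O)c1C
F2 | step 9 | (2RS)-6-hydroxy-2,5,8-trimethyl-2-[(4R,8R)-4,8,12-trimethyltridecyl]chroman-4-one | Cc1cc(O)c(C)c2c1OC(C)(CCC[C@H](C)CCC[C@H](C)CCCC(C)C)CC2=O
F3 | step 9 | (2RS)-6-(tert-butyldimethylsilyloxy)-2,5,8-trimethyl-2-[(4R,8R)-4,8,12-trimethyltridecyl]chroman-4-one | Cc1cc(O[Si](C)(C)C(C)(C)C)c(C)c2c1OC(C)(CCC[C@H](C)CCC[C@H](C)CCCC(C)C)CC2=O
F4 | step 9 | (2R)-6-(tert-butyldimethylsilyloxy)-2,5,8-trimethyl-2-[(4R,8R)-4,8,12-trimethyltridecyl]chroman-4-one | Cc1cc(O[Si](C)(C)C(C)(C)C)c(C)c2c1O[C@](C)(CCC[C@H](C)CCC[C@H](C)CCCC(C)C)CC2=O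
F5 | step 5 | (2R,6R,10R)-6,10,14-trimethylpentadecan-2-yl methanesulfonate | CS(=O)(=O)O[C@H](C)CCC[C@H](C)CCC[C@H](C)CCCC(C)C
F6 | step 2 | (2RS,6R,10R)-6,10,14-trimethylpentadecan-2-ol | CC(O)CCC[C@H](C)CCC[C@H](C)CCCC(C)C
F7 | step 2 | (2R,6R,10R)-6,10,14-trimethylpentadecan-2-yl acetate | CC(=O)O[C@H](C)CCC[C@H](C)CCC[C@H](C)CCCC(C)C
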